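**Retrosynthetic overview**

1. Target ⇐ C3 acetate ⇐ C3/C9 diketo lactone carrying a C11=C12 enone: one hydride operation sets C3 (attack from the lactone face) and turns the enone into the C9 ketone.
2. Key disconnection C3–C4: ring A (C1–C2–C3–C4–C5–C10) is closed last, by acylation of the enolate of the C19→C10 γ-lactone (C4) with a C3 N-methoxy-N-methylamide. In the same flask, just before, C8–C15 enolate alkylation closes the cyclopentane of the bicyclo[3.2.1]octane, so the precursor is only a 4-substituted cyclohexenone tethered to a monocyclic lactone.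
3. That precursor ⇐ C6–C7 Giese union of a bromomethyl lactone with 3-methylenenopinone ((+)-nopinone supplies C13; its cyclobutane is a temporary ring), then cyclobutane opening, enol-acetate dehydrogenation and allylic chlorination.
4. Bromomethyl lactone ⇐ geraniol: Sharpless epoxidation plus SN2 opening at C5 by an isopropenyl copper reagent fix C10 and C5; hydroboration and oxidative lactonisation give the γ-lactone (C19–O–C10), the first ring made.
5. Enabling feature: C4 is both the α-carbon of the γ-lactone (C19) and the neighbour of oxygenated C3 (β-oxy lactone = Claisen/aldol retron), and C10 carries both the lactone oxygen and the C1–C2–C3 arm, so ring A is a 6-oxabicyclo[3.2.1]octanone whose C3–C4 bond can form on one face only; C9=O between quaternary C8 and bridgehead C13 makes its enone non-enolisable. Ring order: γ-lactone, cyclopentane of the bicyclo[3.2.1]octane, ring A.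

Key step: step 13

Remark (assumption and numbering): kaurane numbering is used (C19 = lactone carbonyl, C18/C20 = methyls, C17 = exo-methylene carbon). The SMILES is taken as drawn, which places the C5 side chain and the C3 acetoxy group on the face of ring A opposite to the lactone bridge.

**Route**

Step 1
Reactants: 1 geraniol
Product: 2 (2S,3S)-2,3-epoxygeraniol
Conditions: Ti(OiPr)4 (5 mol%), L-(+)-diethyl tartrate (7 mol%), t-BuOOH, 4 Å MS, CH2Cl2, −20 °C
Reagents that add atoms: tert-butyl hydroperoxide, CC(C)(C)OO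
Why: Sharpless asymmetric epoxidation touches only the allylic alkene, and L-(+)-tartrate should deliver oxygen to the face that gives the (2S,3S)-epoxide, which fixes C10 and, after inversion, C5.

Step 2
Reactants: 2 (2S,3S)-2,3-epoxygeraniol; 3 isopropenylmagnesium bromide
Product: 4 (2R,3S)-3,7-dimethyl-2-(prop-1-en-2-yl)oct-6-ene-1,3-diol
Conditions: 3 (3 equiv), CuI (20 mol%), THF, −30 → 0 °C; aq. NH4Cl
Reagents that add atoms: isopropenylmagnesium bromide, CC(=C)[Mg]Br
Why: Copper-catalysed SN2 opening of the 2,3-epoxy alcohol at C2, the only carbon open to backside attack because C3 is fully substituted; inversion at C2 creates C5 with the isopropenyl group (C4, C18, C19) anti to the C10 oxygen.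

Step 3
Reactants: 4 (2R,3S)-3,7-dimethyl-2-(prop-1-en-2-yl)oct-6-ene-1,3-diol
Product: 6 (2S,3S)-1-bromo-3,7-dimethyl-2-(prop-1-en-2-yl)oct-6-en-3-ol, via primary mesylate 5 (not isolated)
Conditions: MsCl (1.05 equiv), Et3N, CH2Cl2, −20 °C; then LiBr, acetone, 50 °C
Reagents that add atoms: lithium bromide, [Li+].[Br-]; methanesulfonyl chloride, CS(=O)(=O)Cl (atoms only in 5)
Why: Selective sulfonylation of the primary hydroxyl beside the unreactive tertiary one, then Finkelstein-type SN2 displacement; the bromide stores C6 as the later radical precursor and removes a hydroxyl that could compete for the lactone carbonyl.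

Step 4
Reactants: 6 (2S,3S)-1-bromo-3,7-dimethyl-2-(prop-1-en-2-yl)oct-6-en-3-ol
Product: 8 (3S,4S)-3-(bromomethyl)-2,4,8-trimethylnon-7-ene-1,4-diol (C2 epimers), via alkyl-9-BBN adduct 7 (not isolated)
Conditions: 9-BBN (2.5 equiv), THF, 0 °C → rt; then aq. NaOAc, 30% H2O2, 0 °C
Reagents that add atoms: hydrogen peroxide, OO; 9-borabicyclo[3.3.1]nonane, B1C2CCCC1CCC2 (atoms only in 7)
Why: Hydroboration–oxidation; 9-BBN adds anti-Markovnikov to the 1,1-disubstituted isopropenyl group and leaves the trisubstituted alkene, and the new C4 centre need not be controlled because it is enolised in step 13.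

Step 5
Reactants: 8 (3S,4S)-3-(bromomethyl)-2,4,8-trimethylnon-7-ene-1,4-diol
Product: 9 (4S,5S)-4-(bromomethyl)-3,5-dimethyl-5-(4-methylpent-3-en-1-yl)oxolan-2-one (C3 epimers)
Conditions: TEMPO (20 mol%), PhI(OAc)2 (2.5 equiv), CH2Cl2, rt
Reagents that add atoms: none
Why: TEMPO/hypervalent-iodine oxidative lactonisation of a 1,4-diol: the primary alcohol is oxidised to the aldehyde, the tertiary hydroxyl closes the lactol and this is oxidised to the γ-lactone (C19–O–C10), the first ring of the target.

Step 6
Reactants: 9 (4S,5S)-4-(bromomethyl)-3,5-dimethyl-5-(4-methylpent-3-en-1-yl)oxolan-2-one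
Product: 10 3-[(2S,3S)-3-(bromomethyl)-2,4-dimethyl-5-oxooxolan-2-yl]propanoic acid (C4 epimers)
Conditions: RuCl3·xH2O (3 mol%), NaIO4 (4 equiv), CCl4/MeCN/H2O, rt
Reagents that add atoms: sodium periodate, [Na+].[O-]I(=O)(=O)=O; water, O
Why: Ruthenium tetroxide-catalysed oxidative cleavage of the only remaining alkene should give the C3 carboxylic acid and acetone, with lactone and primary bromide inert.

Step 7
Reactants: 10 3-[(2S,3S)-3-(bromomethyl)-2,4-dimethyl-5-oxooxolan-2-yl]propanoic acid; 11 N,O-dimethylhydroxylamine hydrochloride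
Product: 12 3-[(2S,3S)-3-(bromomethyl)-2,4-dimethyl-5-oxooxolan-2-yl]-N-methoxy-N-methylpropanamide (C4 epimers)
Conditions: EDC·HCl, HOBt, N-methylmorpholine, CH2Cl2, 0 °C → rt
Reagents that add atoms: N,O-dimethylhydroxylamine hydrochloride, CNOC.Cl
Why: Carbodiimide amide coupling; the N-methoxy-N-methylamide is a robust C3 acyl donor whose α-CH2 is much less acidic than the lactone α-H and whose tetrahedral adduct does not collapse before work-up.

Step 8
Reactants: 13 (1R,5S)-(+)-nopinone; 14 paraformaldehyde
Product: 15 (1R,5R)-6,6-dimethyl-3-methylidenebicyclo[3.1.1]heptan-2-one (3-methylenenopinone, bridgeheads as in 13)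
Conditions: (CH2O)n, i-Pr2NH·CF3CO2H (1 equiv), CF3CO2H (10 mol%), THF, reflux; used at once
Reagents that add atoms: formaldehyde (as paraformaldehyde), C=O
Why: Mannich condensation/β-elimination (α-methylenation) at C3, the only enolisable position of nopinone since C1 is a bridgehead; the new carbon becomes C7.

Step 9
Reactants: 12 3-[(2S,3S)-3-(bromomethyl)-2,4-dimethyl-5-oxooxolan-2-yl]-N-methoxy-N-methylpropanamide; 15 3-methylenenopinone
Product: 16 N-methoxy-N-methyl-3-[(2S,3S)-3-{2-[(1R,5S)-6,6-dimethyl-2-oxobicyclo[3.1.1]heptan-3-yl]ethyl}-2,4-dimethyl-5-oxooxolan-2-yl]propanamide (epimers at the two CH centres α to the carbonyls)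
Conditions: 15 (3 equiv), Bu3SnH (1.3 equiv, syringe pump), AIBN (cat.), PhH, 80 °C
Reagents that add atoms: none
Why: Giese reaction: the nucleophilic primary C6 radical adds to the exo-methylene of the α-methylene ketone faster than it is reduced at low stannane concentration, forging C6–C7 without base, so lactone and amide are untouched.

Step 10
Reactants: 16 (Giese adduct); 17 acetic anhydride
Product: 18 (4R)-6-{2-[(2S,3S)-2-{3-[methoxy(methyl)amino]-3-oxopropyl}-2,4-dimethyl-5-oxooxolan-3-yl]ethyl}-4-(prop-1-en-2-yl)cyclohex-1-en-1-yl acetate (epimers at C6 of the ring and C4 of the lactone)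
Conditions: BF3·OEt2 (1.5 equiv), Zn(OAc)2 (1.2 equiv), Ac2O, 0 °C → rt
Reagents that add atoms: acetic anhydride, CC(=O)OC(C)=O
Why: Lewis-acid-promoted cyclobutane cleavage of a nopinone-type ketone: the strained bond between the bridgehead α-carbon and CMe2 breaks to a tertiary cation and an enol that is trapped regiospecifically as the acetate, while the cation loses a methyl proton to give the isopropenyl group; the second bridgehead is untouched and becomes C13.

Step 11
Reactants: 18 (enol acetate)
Product: 19 N-methoxy-N-methyl-3-[(2S,3S)-2,4-dimethyl-5-oxo-3-{2-[(5S)-2-oxo-5-(prop-1-en-2-yl)cyclohex-3-en-1-yl]ethyl}oxolan-2-yl]propanamide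
Conditions: Pd(OAc)2 (5 mol%), dppe (5 mol%), allyl methyl carbonate (2 equiv), Bu3SnOMe (20 mol%), MeCN, reflux
Reagents that add atoms: none
Why: Palladium-catalysed dehydrogenation of an enol acetate (tin enolate, allylpalladium enolate, β-hydride elimination; a Saegusa-type oxidation with allyl carbonate as oxidant) places the double bond at C11=C12 on the side defined by the enol acetate, so C8–H is the only α′-position.

Step 12
Reactants: 19 (isopropenyl enone)
Product: 20 N-methoxy-N-methyl-3-[(2S,3S)-3-{2-[(5S)-5-(3-chloroprop-1-en-2-yl)-2-oxocyclohex-3-en-1-yl]ethyl}-2,4-dimethyl-5-oxooxolan-2-yl]propanamide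
Conditions: Ca(OCl)2, solid CO2, CH2Cl2/H2O, 0 °C
Reagents that add atoms: calcium hypochlorite, [Ca+2].[O-]Cl.[O-]Cl
Why: Ene-type allylic chlorination of the electron-rich 1,1-disubstituted alkene by HOCl with double-bond shift, as known for isopropenyl groups of p-menthenones; the electron-poor enone is not attacked.

Step 13
Reactants: 20 (chloro enone)
Product: 22 (4S,5S,8S,10S,13S)-3,9-dioxo-9,10-secokaura-11,16-dien-19,10-olide, via bicyclic enone amide 21 (not isolated)
Conditions: LDA (1.05 equiv), THF, −78 → 0 °C; then LiHMDS (2.5 equiv), −78 → 0 °C; aq. NH4Cl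
Reagents that add atoms: none
Why: The kinetic amide base first removes the most acidic proton, C8–H (α′ of the enone), and the cross-conjugated enolate displaces the allylic chloride intramolecularly (enolate C-alkylation, 5-(enolexo)-exo-tet; SN2 and SN2′ give the same product because the 2-substituted allyl unit is symmetric), which closes the cyclopentane of the bicyclo[3.2.1]octane (21). Enone 21 has no enolisable position left (C8 quaternary, C13 a bridgehead), so the second base can only deprotonate C4–H of the lactone (the amide α-CH2 is several pKa units less acidic), and the lactone enolate adds to the amide carbonyl in a 6-(enolexo)-exo-trig closure to a lithium-chelated tetrahedral adduct that releases the C3 ketone only on work-up (Claisen/Dieckmann-type acylation of an ester enolate by an N-methoxy-N-methylamide; the closest structural analogy is the reversible C3–C4 aldol closure of gibberellin A-ring lactones). The new C8 centre is dictated by C13, because the chloromethylvinyl arm can reach only the enolate face on which it stands. The new C4 centre is dictated by C10, because the C1–C2–C3 arm reaches C4 only on the lactone face cis to C1, so C3 is bonded cis to C1 and the C18 methyl ends on the side of the C20 methyl. The step needs site selectivity in the two deprotonations and the order bicycle before ring A; both follow from the acidity order ketone α′-H > lactone α-H > amide α-H, from the staged base addition, and from the stable tetrahedral adduct, which prevents retro-Claisen cleavage.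

Step 14
Reactants: 22 (diketo lactone)
Product: 23 (3S,4S,5S,8S,10S,13R)-3-hydroxy-9-oxo-9,10-secokaur-16-en-19,10-olide
Conditions: L-Selectride (3 equiv), THF, −78 °C; aq. NH4Cl at −78 °C
Reagents that add atoms: none
Why: Selectride reduction: hydride should enter the C3 ketone from the lactone-bridge face, because the opposite axial trajectory is blocked by the syn-axial C5 side chain, giving the C3 alcohol cis to that chain; the same reagent reduces the β-unsubstituted, α′-quaternary enone in 1,4 fashion to an enolate that shields C9 from further reduction and gives the C9 ketone on protonation.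

Step 15
Reactants: 23 (hydroxy keto lactone); 17 acetic anhydride
Product: 24 (3S,4S,5S,8S,10S,13R)-3-acetoxy-9-oxo-9,10-secokaur-16-en-19,10-olide (target)
Conditions: Ac2O, DMAP, Et3N, CH2Cl2, rt
Reagents that add atoms: acetic anhydride, CC(=O)OC(C)=O
Why: DMAP-catalysed acylation of the hindered secondary alcohol under mild, weakly basic conditions that should not trigger retro-aldol opening of the β-hydroxy lactone.

**Compound list**

1 | geraniol, (2E)-3,7-dimethylocta-2,6-dien-1-ol | CC(C)=CCC/C(C)=C/CO | starting material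
2 | (2S,3S)-2,3-epoxygeraniol | OC[C@@H]1O[C@@]1(C)CCC=C(C)C | intermediate
3 | isopropenylmagnesium bromide | CC(=C)[Mg]Br | starting material
4 | (2R,3S)-3,7-dimethyl-2-(prop-1-en-2-yl)oct-6-ene-1,3-diol | OC[C@@H](C(C)=C)[C@@](C)(O)CCC=C(C)C | intermediate
5 | (2R,3S)-3-hydroxy-3,7-dimethyl-2-(prop-1-en-2-yl)oct-6-en-1-yl methanesulfonate | CS(=O)(=O)OC[C@@H](C(C)=C)[C@@](C)(O)CCC=C(C)C | intermediate (not isolated)
6 | (2S,3S)-1-bromo-3,7-dimethyl-2-(prop-1-en-2-yl)oct-6-en-3-ol | BrC[C@@H](C(C)=C)[C@@](C)(O)CCC=C(C)C | intermediate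
7 | (3S,4S)-1-(9-borabicyclo[3.3.1]nonan-9-yl)-3-(bromomethyl)-2,4,8-trimethylnon-7-en-4-ol (C2 epimers; tertiary hydroxyl drawn free) | BrC[C@@H](C(C)CB1C2CCCC1CCC2)[C@@](C)(O)CCC=C(C)C | intermediate (not isolated)
8 | (3S,4S)-3-(bromomethyl)-2,4,8-trimethylnon-7-ene-1,4-diol (C2 epimers) | BrC[C@@H](C(C)CO)[C@@](C)(O)CCC=C(C)C | intermediate
9 | (4S,5S)-4-(bromomethyl)-3,5-dimethyl-5-(4-methylpent-3-en-1-yl)oxolan-2-one (C3 epimers) | BrC[C@H]1C(C)C(=O)O[C@@]1(C)CCC=C(C)C | intermediate
10 | 3-[(2S,3S)-3-(bromomethyl)-2,4-dimethyl-5-oxooxolan-2-yl]propanoic acid (C4 epimers) | BrC[C@H]1C(C)C(=O)O[C@@]1(C)CCC(O)=O | intermediate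
11 | N,O-dimethylhydroxylamine hydrochloride | CNOC.Cl | starting material
12 | 3-[(2S,3S)-3-(bromomethyl)-2,4-dimethyl-5-oxooxolan-2-yl]-N-methoxy-N-methylpropanamide (C4 epimers) | BrC[C@H]1C(C)C(=O)O[C@@]1(C)CCC(=O)N(C)OC | intermediate
13 | (1R,5S)-(+)-nopinone, 6,6-dimethylbicyclo[3.1.1]heptan-2-one | O=C1CC[C@H]2C[C@@H]1C2(C)C | starting material
14 | paraformaldehyde (formaldehyde) | C=O | starting material
15 | (1R,5R)-6,6-dimethyl-3-methylidenebicyclo[3.1.1]heptan-2-one (3-methylenenopinone) | O=C1C(=C)C[C@H]2C[C@@H]1C2(C)C | intermediate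
16 | N-methoxy-N-methyl-3-[(2S,3S)-3-{2-[(1R,5S)-6,6-dimethyl-2-oxobicyclo[3.1.1]heptan-3-yl]ethyl}-2,4-dimethyl-5-oxooxolan-2-yl]propanamide (epimers α to both carbonyls) | O=C1C(CC[C@H]3C(C)C(=O)O[C@@]3(C)CCC(=O)N(C)OC)C[C@H]2C[C@@H]1C2(C)C | intermediate
17 | acetic anhydride | CC(=O)OC(C)=O | starting material
18 | (4R)-6-{2-[(2S,3S)-2-{3-[methoxy(methyl)amino]-3-oxopropyl}-2,4-dimethyl-5-oxooxolan-3-yl]ethyl}-4-(prop-1-en-2-yl)cyclohex-1-en-1-yl acetate | CC(=O)OC1=CC[C@@H](C(C)=C)CC1CC[C@H]2C(C)C(=O)O[C@@]2(C)CCC(=O)N(C)OC | intermediate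
19 | N-methoxy-N-methyl-3-[(2S,3S)-2,4-dimethyl-5-oxo-3-{2-[(5S)-2-oxo-5-(prop-1-en-2-yl)cyclohex-3-en-1-yl]ethyl}oxolan-2-yl]propanamide | O=C1C=C[C@@H](C(C)=C)CC1CC[C@H]2C(C)C(=O)O[C@@]2(C)CCC(=O)N(C)OC | intermediate
20 | N-methoxy-N-methyl-3-[(2S,3S)-3-{2-[(5S)-5-(3-chloroprop-1-en-2-yl)-2-oxocyclohex-3-en-1-yl]ethyl}-2,4-dimethyl-5-oxooxolan-2-yl]propanamide | O=C1C=C[C@@H](C(=C)CCl)CC1CC[C@H]2C(C)C(=O)O[C@@]2(C)CCC(=O)N(C)OC | intermediate
21 | N-methoxy-N-methyl-3-[(2S,3S)-2,4-dimethyl-3-{2-[(1S,5S)-6-methylidene-2-oxobicyclo[3.2.1]oct-3-en-1-yl]ethyl}-5-oxooxolan-2-yl]propanamide | C=C1C[C@]2(CC[C@H]3C(C)C(=O)O[C@@]3(C)CCC(=O)N(C)OC)C[C@H]1C=CC2=O | intermediate (not isolated)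
22 | (4S,5S,8S,10S,13S)-3,9-dioxo-9,10-secokaura-11,16-dien-19,10-olide | C=C1C[C@]2(CC[C@H]3[C@]4(C)C(=O)O[C@@]3(C)CCC4=O)C[C@H]1C=CC2=O | intermediate
23 | (3S,4S,5S,8S,10S,13R)-3-hydroxy-9-oxo-9,10-secokaur-16-en-19,10-olide | C=C1C[C@]2(CC[C@H]3[C@]4(C)C(=O)O[C@@]3(C)CC[C@@H]4O)C[C@H]1CCC2=O | intermediate
24 | (3S,4S,5S,8S,10S,13R)-3-acetoxy-9-oxo-9,10-secokaur-16-en-19,10-olide | C=C1C[C@]2(CC[C@H]3[C@]4(C)C(=O)O[C@@]3(C)CC[C@@H]4OC(C)=O)C[C@H]1CCC2=O | target

**Step count and risks**

Total steps: 15. Longest linear sequence: 14 (geraniol 1 to target 24; step 8 lies on the nopinone branch).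

Step 13 (key step). What may go wrong: competing γ-deprotonation at C13 followed by three-membered ring closure onto the allylic chloride; slow or reversible addition of the hindered tertiary lactone enolate to the amide, because the new tetrahedral C3 sits syn to the axial C5 side chain; deprotonation at the amide α-CH2 and attack on the lactone carbonyl. The fallback sets out from 20 and comes back at 22. Only the LDA stage is run and the bicyclic enone amide 21 is isolated. The amide is reduced with Cp2Zr(H)Cl (THF, rt, short contact) to the bicyclic enone lactone aldehyde F1. Ring A is then closed by the base-mediated aldol of the lactone enolate with the C3 aldehyde (KOt-Bu, t-BuOH/THF, 0 °C, as in gibberellin A-ring chemistry) to give the bridged C3 carbinols F2 (C3 epimers). Dess–Martin oxidation of F2 gives 22.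

Step 10. What may go wrong: capture of the tertiary cation by acetate instead of proton loss, or proton loss towards the isopropylidene isomer, which would spoil the allylic chlorination. The fallback sets out from 16 and comes back at 19. The cyclobutane is opened with iodotrimethylsilane (TMSCl, NaI, MeCN, −20 °C), so that the cation is trapped by iodide and the enol as the silyl ether, giving the silyl enol ether tertiary iodide F3. Dehydrohalogenation with DBU gives the isopropenyl silyl enol ether F4. Saegusa–Ito oxidation of F4 (Pd(OAc)2, MeCN) gives enone 19 directly, without 18 and step 11.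

Step 14. What may go wrong: 1,2- instead of 1,4-reduction of the enone, incomplete facial selectivity at C3, or retro-aldol opening of the lithium aldolate during work-up. The fallback sets out from 22 and comes back at 24. The activated β-keto lactone carbonyl alone is reduced with NaBH4 (MeOH/CH2Cl2, −78 °C; the enone carbonyl beside quaternary C8 stays) to the enone hydroxy lactone F5. Acetylation (Ac2O, DMAP) gives the enone acetate F6. Conjugate reduction of the enone with [(Ph3P)CuH]6 (toluene, H2O, rt) then gives 24.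

**Further compounds**

F1 | step 13 | 3-[(2S,3S)-2,4-dimethyl-3-{2-[(1S,5S)-6-methylidene-2-oxobicyclo[3.2.1]oct-3-en-1-yl]ethyl}-5-oxooxolan-2-yl]propanal | C=C1C[C@]2(CC[C@H]3C(C)C(=O)O[C@@]3(C)CCC=O)C[C@H]1C=CC2=O
F2 | step 13 | (4S,5S,8S,10S,13S)-3-hydroxy-9-oxo-9,10-secokaura-11,16-dien-19,10-olide (C3 epimers) | C=C1C[C@]2(CC[C@H]3[C@]4(C)C(=O)O[C@@]3(C)CCC4O)C[C@H]1C=CC2=O
F3 | step 10 | N-methoxy-N-methyl-3-[(2S,3S)-3-{2-[(5R)-5-(2-iodopropan-2-yl)-2-(trimethylsilyloxy)cyclohex-2-en-1-yl]ethyl}-2,4-dimethyl-5-oxooxolan-2-yl]propanamide | C[Si](C)(C)OC1=CC[C@@H](C(C)(C)I)CC1CC[C@H]2C(C)C(=O)O[C@@]2(C)CCC(=O)N(C)OC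
F4 | step 10 | N-methoxy-N-methyl-3-[(2S,3S)-2,4-dimethyl-5-oxo-3-{2-[(5R)-5-(prop-1-en-2-yl)-2-(trimethylsilyloxy)cyclohex-2-en-1-yl]ethyl}oxolan-2-yl]propanamide | C[Si](C)(C)OC1=CC[C@@H](C(C)=C)CC1CC[C@H]2C(C)C(=O)O[C@@]2(C)CCC(=O)N(C)OC
F5 | step 14 | (3S,4S,5S,8S,10S,13S)-3-hydroxy-9-oxo-9,10-secokaura-11,16-dien-19,10-olide | C=C1C[C@]2(CC[C@H]3[C@]4(C)C(=O)O[C@@]3(C)CC[C@@H]4O)C[C@H]1C=CC2=O
F6 | step 14 | (3S,4S,5S,8S,10S,13S)-3-acetoxy-9-oxo-9,10-secokaura-11,16-dien-19,10-olide | C=C1C[C@]2(CC[C@H]3[C@]4(C)C(=O)O[C@@]3(C)CC[C@@H]4OC(C)=O)C[C@H]1C=CC2=O
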